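**Retrosynthetic overview**
1. Target 18 ⇐ O-demethylation and C8-debromination of the tri-formyl pentamethyl ether 16; the three CHO groups ⇐ Rieche formylation of 14, where the C8 bromine blocks the only unwanted ring position.
2. C4 isobutyl ⇐ C4 nitromethyl (Nef reaction, isopropylidene Wittig, hydrogenation).
3. C2–aryl bond ⇐ Friedel–Crafts arylation of lactol 7 (oxocarbenium ion) with 1,3,5-trimethoxybenzene, trans to the C3 isopropyl group.
4. C3–C4 bond with both stereocentres ⇐ amine-catalysed Michael addition of 3-methylbutanal to nitrostyrene 4; hemiacetalisation closes the pyran ring, the only ring that is built (both benzene rings are bought).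
5. 4 ⇐ Henry condensation of ortho-brominated 2-hydroxy-4,6-dimethoxybenzaldehyde with nitromethane.

Assumption: the identifier is taken to mean exactly the given SMILES, i.e. the (2R,3R,4S) enantiomer with 2,3-trans and 3,4-cis substituents.

**Route**

Step 1
Reactants: 1 2-hydroxy-4,6-dimethoxybenzaldehyde
Product: 2 3-bromo-2-hydroxy-4,6-dimethoxybenzaldehyde
Conditions: NBS (1.0 equiv), i-Pr2NH (10 mol%), CH2Cl2, 0 °C
Reagents that add atoms: N-bromosuccinimide, O=C1CCC(=O)N1Br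
Why: Amine-mediated electrophilic aromatic bromination is expected to deliver bromine ortho to the hydrogen-bonded phenol OH (the future C8); the regiochemistry should be confirmed by NOE/HMBC.

Step 2
Reactants: 2 3-bromo-2-hydroxy-4,6-dimethoxybenzaldehyde; 3 nitromethane
Product: 4 2-bromo-3,5-dimethoxy-6-[(E)-2-nitroethenyl]phenol
Conditions: 3 (excess, as solvent), NH4OAc (30 mol%), 90 °C
Reagents that add atoms: none
Why: Henry (nitroaldol) condensation with loss of water gives the thermodynamically favoured E-nitroalkene, as is routine for salicylaldehydes.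

Step 3
Reactants: 4 2-bromo-3,5-dimethoxy-6-[(E)-2-nitroethenyl]phenol; 5 3-methylbutanal
Product: 7 (3R,4S)-8-bromo-5,7-dimethoxy-4-(nitromethyl)-3-(propan-2-yl)chroman-2-ol (C2 anomers), via open-chain nitro aldehyde 6 (not isolated)
Conditions: (S)-α,α-diphenylprolinol TMS ether (20 mol%), PhCO2H (20 mol%), 5 (3 equiv), toluene, rt, 48 h
Reagents that add atoms: none
Why: Enamine-catalysed asymmetric Michael addition: the E-enamine attacks the nitroalkene through the synclinal transition state on the face away from the CPh2OTMS group, giving the syn (2R,3S) adduct, which closes to the 3,4-cis lactol (C3 R, C4 S).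

Step 4
Reactants: 7 (3R,4S)-8-bromo-5,7-dimethoxy-4-(nitromethyl)-3-(propan-2-yl)chroman-2-ol; 8 1,3,5-trimethoxybenzene
Product: 10 (2R,3R,4S)-8-bromo-5,7-dimethoxy-4-(nitromethyl)-3-(propan-2-yl)-2-(2,4,6-trimethoxyphenyl)chromane, via oxocarbenium ion 9 (not isolated)
Conditions: 8 (1.5 equiv), BF3·OEt2 (30 mol%), 4 Å MS, CH2Cl2, −78 → −20 °C; Et3N quench
Reagents that add atoms: none
Why: Friedel–Crafts arylation of the cyclic oxocarbenium ion (C-glycosylation type): the arene attacks C2 on the face opposite the C3 isopropyl and the pseudo-axial C4 substituent, giving the 2,3-trans (2R) chromane, which is also the thermodynamic isomer.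

Step 5
Reactants: 10 (2R,3R,4S)-8-bromo-5,7-dimethoxy-4-(nitromethyl)-3-(propan-2-yl)-2-(2,4,6-trimethoxyphenyl)chromane
Product: 12 (2R,3R,4S)-8-bromo-5,7-dimethoxy-3-(propan-2-yl)-2-(2,4,6-trimethoxyphenyl)chromane-4-carbaldehyde, via potassium nitronate 11 (not isolated)
Conditions: KOtBu (1.05 equiv), THF, 0 °C; then DMDO (1.2 equiv, acetone), 0 °C, 10 min
Reagents that add atoms: dimethyldioxirane, CC1(C)OO1; potassium tert-butoxide, CC(C)(C)[O-].[K+] (supplies only the potassium of 11)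
Why: Oxidative Nef reaction: deprotonation occurs only at CH2NO2 and the nitronate C=N is oxidised far faster than the arenes, so no stereocentre is touched.

Step 6
Reactants: 12 (2R,3R,4S)-8-bromo-5,7-dimethoxy-3-(propan-2-yl)-2-(2,4,6-trimethoxyphenyl)chromane-4-carbaldehyde
Product: 13 (2R,3R,4S)-8-bromo-5,7-dimethoxy-4-(2-methylprop-1-en-1-yl)-3-(propan-2-yl)-2-(2,4,6-trimethoxyphenyl)chromane
Conditions: i-PrPPh3I (2.0 equiv), n-BuLi (1.9 equiv), THF, 0 °C; then 12, −78 °C → rt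
Reagents that add atoms: isopropyltriphenylphosphonium iodide, CC(C)[P+](c1ccccc1)(c1ccccc1)c1ccccc1.[I-]
Why: Wittig olefination with the preformed non-stabilised ylide at low temperature; the aryl bromide is inert to the ylide, and C4 is expected to keep its configuration because the 3,4-cis arrangement (C4 substituent pseudo-axial, away from the 5-OMe) should be the more stable one.

Step 7
Reactants: 13 (2R,3R,4S)-8-bromo-5,7-dimethoxy-4-(2-methylprop-1-en-1-yl)-3-(propan-2-yl)-2-(2,4,6-trimethoxyphenyl)chromane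
Product: 14 (2R,3R,4S)-8-bromo-5,7-dimethoxy-4-(2-methylpropyl)-3-(propan-2-yl)-2-(2,4,6-trimethoxyphenyl)chromane
Conditions: H2 (1–4 atm), [Ir(cod)(PCy3)(py)]PF6 (5 mol%), CH2Cl2, rt
Reagents that add atoms: none
Why: Homogeneous (Crabtree) hydrogenation reduces the trisubstituted alkene without hydrogenolysing the aryl bromide or the benzylic C2–O bond; no stereocentre is created.

Step 8
Reactants: 14 (2R,3R,4S)-8-bromo-5,7-dimethoxy-4-(2-methylpropyl)-3-(propan-2-yl)-2-(2,4,6-trimethoxyphenyl)chromane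
Product: 16 5-[(2R,3R,4S)-8-bromo-6-formyl-5,7-dimethoxy-4-(2-methylpropyl)-3-(propan-2-yl)chroman-2-yl]-2,4,6-trimethoxybenzene-1,3-dicarbaldehyde, via tris(chloro-methoxymethyl) arene 15 (not isolated)
Conditions: Cl2CHOMe (8 equiv), TiCl4 (8 equiv), CH2Cl2, −78 → 0 °C; then ice-water
Reagents that add atoms: dichloromethyl methyl ether, COC(Cl)Cl; water, O
Why: Rieche formylation (electrophilic aromatic substitution) at the only three free ring positions (C6, C3′, C5′) since C8 is blocked by bromine; the α-chloro ethers hydrolyse to aldehydes on work-up.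

Step 9
Reactants: 16 5-[(2R,3R,4S)-8-bromo-6-formyl-5,7-dimethoxy-4-(2-methylpropyl)-3-(propan-2-yl)chroman-2-yl]-2,4,6-trimethoxybenzene-1,3-dicarbaldehyde
Product: 17 5-[(2R,3R,4S)-6-formyl-5,7-dimethoxy-4-(2-methylpropyl)-3-(propan-2-yl)chroman-2-yl]-2,4,6-trimethoxybenzene-1,3-dicarbaldehyde
Conditions: Pd(OAc)2 (5 mol%), XPhos (10 mol%), HCO2Na (3 equiv), DMF, 80 °C
Reagents that add atoms: none
Why: Palladium-catalysed hydrodehalogenation with formate as hydride donor removes the blocking bromine and should leave the aryl aldehydes, the benzylic ether and the stereocentres untouched.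

Step 10
Reactants: 17 5-[(2R,3R,4S)-6-formyl-5,7-dimethoxy-4-(2-methylpropyl)-3-(propan-2-yl)chroman-2-yl]-2,4,6-trimethoxybenzene-1,3-dicarbaldehyde
Product: 18 5-[(2R,3R,4S)-6-formyl-5,7-dihydroxy-4-(2-methylpropyl)-3-(propan-2-yl)chroman-2-yl]-2,4,6-trihydroxybenzene-1,3-dicarbaldehyde (CNP0328914.1)
Conditions: BBr3 (12 equiv), CH2Cl2, −78 → 0 °C; then H2O
Reagents that add atoms: none
Why: Lewis-acid ether cleavage, assisted by chelation because every methoxy group is ortho to a formyl group; the electron-poor rings disfavour ionisation of the C2–O bond, so the ring and its stereocentres should be retained.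

**Compound list**
1 | 2-hydroxy-4,6-dimethoxybenzaldehyde | COc1cc(O)c(C=O)c(OC)c1 | starting material
2 | 3-bromo-2-hydroxy-4,6-dimethoxybenzaldehyde | COc1cc(OC)c(C=O)c(O)c1Br | intermediate
3 | nitromethane | C[N+](=O)[O-] | starting material
4 | 2-bromo-3,5-dimethoxy-6-[(E)-2-nitroethenyl]phenol | COc1cc(OC)c(/C=C/[N+](=O)[O-])c(O)c1Br | intermediate
5 | 3-methylbutanal | CC(C)CC=O | starting material
6 | (2R,3S)-3-(3-bromo-2-hydroxy-4,6-dimethoxyphenyl)-4-nitro-2-(propan-2-yl)butanal | O=[N+]([O-])C[C@H](c1c(OC)cc(OC)c(Br)c1O)[C@H](C=O)C(C)C | intermediate (not isolated)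
7 | (3R,4S)-8-bromo-5,7-dimethoxy-4-(nitromethyl)-3-(propan-2-yl)chroman-2-ol (C2 anomers) | O=[N+]([O-])C[C@@H]1c2c(OC)cc(OC)c(Br)c2OC(O)[C@@H]1C(C)C | intermediate
8 | 1,3,5-trimethoxybenzene | COc1cc(OC)cc(OC)c1 | starting material
9 | (3R,4S)-8-bromo-5,7-dimethoxy-4-(nitromethyl)-3-(propan-2-yl)-3,4-dihydrochromenylium (oxocarbenium ion) | O=[N+]([O-])C[C@@H]1c2c(OC)cc(OC)c(Br)c2[O+]=C[C@@H]1C(C)C | intermediate (not isolated)
10 | (2R,3R,4S)-8-bromo-5,7-dimethoxy-4-(nitromethyl)-3-(propan-2-yl)-2-(2,4,6-trimethoxyphenyl)chromane | O=[N+]([O-])C[C@@H]1c2c(OC)cc(OC)c(Br)c2O[C@@H](c2c(OC)cc(OC)cc2OC)[C@@H]1C(C)C | intermediate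
11 | potassium nitronate of 10 | [K+].[O-][N+]([O-])=C[C@@H]1c2c(OC)cc(OC)c(Br)c2O[C@@H](c2c(OC)cc(OC)cc2OC)[C@@H]1C(C)C | intermediate (not isolated)
12 | (2R,3R,4S)-8-bromo-5,7-dimethoxy-3-(propan-2-yl)-2-(2,4,6-trimethoxyphenyl)chromane-4-carbaldehyde | O=C[C@@H]1c2c(OC)cc(OC)c(Br)c2O[C@@H](c2c(OC)cc(OC)cc2OC)[C@@H]1C(C)C | intermediate
13 | (2R,3R,4S)-8-bromo-5,7-dimethoxy-4-(2-methylprop-1-en-1-yl)-3-(propan-2-yl)-2-(2,4,6-trimethoxyphenyl)chromane | CC(C)=C[C@@H]1c2c(OC)cc(OC)c(Br)c2O[C@@H](c2c(OC)cc(OC)cc2OC)[C@@H]1C(C)C | intermediate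
14 | (2R,3R,4S)-8-bromo-5,7-dimethoxy-4-(2-methylpropyl)-3-(propan-2-yl)-2-(2,4,6-trimethoxyphenyl)chromane | CC(C)C[C@@H]1c2c(OC)cc(OC)c(Br)c2O[C@@H](c2c(OC)cc(OC)cc2OC)[C@@H]1C(C)C | intermediate
15 | (2R,3R,4S)-8-bromo-6-[chloro(methoxy)methyl]-2-{3,5-bis[chloro(methoxy)methyl]-2,4,6-trimethoxyphenyl}-5,7-dimethoxy-4-(2-methylpropyl)-3-(propan-2-yl)chromane | CC(C)C[C@@H]1c2c(OC)c(C(Cl)OC)c(OC)c(Br)c2O[C@@H](c2c(OC)c(C(Cl)OC)c(OC)c(C(Cl)OC)c2OC)[C@@H]1C(C)C | intermediate (not isolated)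
16 | 5-[(2R,3R,4S)-8-bromo-6-formyl-5,7-dimethoxy-4-(2-methylpropyl)-3-(propan-2-yl)chroman-2-yl]-2,4,6-trimethoxybenzene-1,3-dicarbaldehyde | CC(C)C[C@@H]1c2c(OC)c(C=O)c(OC)c(Br)c2O[C@@H](c2c(OC)c(C=O)c(OC)c(C=O)c2OC)[C@@H]1C(C)C | intermediate
17 | 5-[(2R,3R,4S)-6-formyl-5,7-dimethoxy-4-(2-methylpropyl)-3-(propan-2-yl)chroman-2-yl]-2,4,6-trimethoxybenzene-1,3-dicarbaldehyde | CC(C)C[C@@H]1c2c(OC)c(C=O)c(OC)cc2O[C@@H](c2c(OC)c(C=O)c(OC)c(C=O)c2OC)[C@@H]1C(C)C | intermediate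
18 | 5-[(2R,3R,4S)-6-formyl-5,7-dihydroxy-4-(2-methylpropyl)-3-(propan-2-yl)chroman-2-yl]-2,4,6-trihydroxybenzene-1,3-dicarbaldehyde | CC(C)C[C@@H]1c2c(cc(O)c(C=O)c2O)O[C@@H](c2c(O)c(C=O)c(O)c(C=O)c2O)[C@@H]1C(C)C | target

**Summary**
Total steps: 10. Longest linear sequence: 10 steps (1 → 18).

**Steps most likely to fail, with fallbacks**

Step 4. The lactol arylation can over-react: the product can re-ionise at C2 and take up a second arene to give a diarylmethane, and acid can erode C3 through the 4H-chromene. The fallback builds the isobutyl group first and brings ring B in as an organometallic. It sets out from 7, which is protected as the methyl acetal (3R,4S)-8-bromo-2,5,7-trimethoxy-4-(nitromethyl)-3-(propan-2-yl)chromane F1 (HC(OMe)3, MeOH, PPTS). The nitronate/DMDO Nef reaction gives (3R,4S)-8-bromo-2,5,7-trimethoxy-3-(propan-2-yl)chromane-4-carbaldehyde F2. Wittig reaction with Ph3P=CMe2 gives (3R,4S)-8-bromo-2,5,7-trimethoxy-4-(2-methylprop-1-en-1-yl)-3-(propan-2-yl)chromane F3, and Crabtree hydrogenation gives (3R,4S)-8-bromo-2,5,7-trimethoxy-4-(2-methylpropyl)-3-(propan-2-yl)chromane F4. Aqueous AcOH/THF then frees the lactol (3R,4S)-8-bromo-5,7-dimethoxy-4-(2-methylpropyl)-3-(propan-2-yl)chroman-2-ol F5. 2,4,6-Trimethoxyphenylmagnesium bromide (3 equiv, THF, 0 °C → rt) adds to its ring-opened hydroxy aldehyde to give (2R,3S)-3-(3-bromo-2-hydroxy-4,6-dimethoxyphenyl)-5-methyl-2-(propan-2-yl)-1-(2,4,6-trimethoxyphenyl)hexan-1-ol F6. PPTS in CH2Cl2 closes the ring through the trimethoxybenzyl cation, trans to the isopropyl group, and the route is rejoined at 14.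

Step 6. The aldehyde is hindered and its α-carbon (C4) is benzylic and epimerisable, so the basic ylide may give low conversion or a C4 mixture. The fallback replaces olefination by sp3–sp3 coupling and sets out from 12. NaBH4 (MeOH, 0 °C) gives [(2R,3R,4S)-8-bromo-5,7-dimethoxy-3-(propan-2-yl)-2-(2,4,6-trimethoxyphenyl)chroman-4-yl]methanol F7, which removes the epimerisation risk at once. I2, PPh3 and imidazole give (2R,3R,4S)-8-bromo-4-(iodomethyl)-5,7-dimethoxy-3-(propan-2-yl)-2-(2,4,6-trimethoxyphenyl)chromane F8. Copper-catalysed coupling with i-PrMgCl (Li2CuCl4 cat., THF, −20 °C) gives the isobutyl compound directly and rejoins the route at 14.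

Step 8. Before ring B is deactivated by its first formyl group, TiCl4 can ionise the C2–O bond (ring opening, loss of C3 integrity, retro-Friedel–Crafts), and the third formylation may stall. The fallback formylates the free phenols instead and sets out from 14. BBr3 (CH2Cl2, −78 → 0 °C) gives 2-[(2R,3R,4S)-8-bromo-5,7-dihydroxy-4-(2-methylpropyl)-3-(propan-2-yl)chroman-2-yl]benzene-1,3,5-triol F9. Vilsmeier–Haack formylation (POCl3, DMF, MeCN, rt; aqueous hydrolysis) at the three free positions ortho to OH gives 5-[(2R,3R,4S)-8-bromo-6-formyl-5,7-dihydroxy-4-(2-methylpropyl)-3-(propan-2-yl)chroman-2-yl]-2,4,6-trihydroxybenzene-1,3-dicarbaldehyde F10. Pd-catalysed formate hydrodebromination (Pd(OAc)2, XPhos, HCO2Na, DMF) then arrives at 18.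

**Further compounds**
F1 | step 4 | (3R,4S)-8-bromo-2,5,7-trimethoxy-4-(nitromethyl)-3-(propan-2-yl)chromane | O=[N+]([O-])C[C@@H]1c2c(OC)cc(OC)c(Br)c2OC(OC)[C@@H]1C(C)C
F2 | step 4 | (3R,4S)-8-bromo-2,5,7-trimethoxy-3-(propan-2-yl)chromane-4-carbaldehyde | O=C[C@@H]1c2c(OC)cc(OC)c(Br)c2OC(OC)[C@@H]1C(C)C
F3 | step 4 | (3R,4S)-8-bromo-2,5,7-trimethoxy-4-(2-methylprop-1-en-1-yl)-3-(propan-2-yl)chromane | CC(C)=C[C@@H]1c2c(OC)cc(OC)c(Br)c2OC(OC)[C@@H]1C(C)C
F4 | step 4 | (3R,4S)-8-bromo-2,5,7-trimethoxy-4-(2-methylpropyl)-3-(propan-2-yl)chromane | CC(C)C[C@@H]1c2c(OC)cc(OC)c(Br)c2OC(OC)[C@@H]1C(C)C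
F5 | step 4 | (3R,4S)-8-bromo-5,7-dimethoxy-4-(2-methylpropyl)-3-(propan-2-yl)chroman-2-ol | CC(C)C[C@@H]1c2c(OC)cc(OC)c(Br)c2OC(O)[C@@H]1C(C)C
F6 | step 4 | (2R,3S)-3-(3-bromo-2-hydroxy-4,6-dimethoxyphenyl)-5-methyl-2-(propan-2-yl)-1-(2,4,6-trimethoxyphenyl)hexan-1-ol | CC(C)C[C@H](c1c(OC)cc(OC)c(Br)c1O)[C@@H](C(C)C)C(O)c1c(OC)cc(OC)cc1OC
F7 | step 6 | [(2R,3R,4S)-8-bromo-5,7-dimethoxy-3-(propan-2-yl)-2-(2,4,6-trimethoxyphenyl)chroman-4-yl]methanol | OC[C@@H]1c2c(OC)cc(OC)c(Br)c2O[C@@H](c2c(OC)cc(OC)cc2OC)[C@@H]1C(C)C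
F8 | step 6 | (2R,3R,4S)-8-bromo-4-(iodomethyl)-5,7-dimethoxy-3-(propan-2-yl)-2-(2,4,6-trimethoxyphenyl)chromane | IC[C@@H]1c2c(OC)cc(OC)c(Br)c2O[C@@H](c2c(OC)cc(OC)cc2OC)[C@@H]1C(C)C
F9 | step 8 | 2-[(2R,3R,4S)-8-bromo-5,7-dihydroxy-4-(2-methylpropyl)-3-(propan-2-yl)chroman-2-yl]benzene-1,3,5-triol | CC(C)C[C@@H]1c2c(O)cc(O)c(Br)c2O[C@@H](c2c(O)cc(O)cc2O)[C@@H]1C(C)C
F10 | step 8 | 5-[(2R,3R,4S)-8-bromo-6-formyl-5,7-dihydroxy-4-(2-methylpropyl)-3-(propan-2-yl)chroman-2-yl]-2,4,6-trihydroxybenzene-1,3-dicarbaldehyde | CC(C)C[C@@H]1c2c(O)c(C=O)c(O)c(Br)c2O[C@@H](c2c(O)c(C=O)c(O)c(C=O)c2O)[C@@H]1C(C)C
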